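**Plan**
- Retrosynthesis: the exocyclic C11=C13 is cut first (C11 phosphonate + formaldehyde). The ten-membered carbocycle is then opened at the C1–C10 single bond (alkenyl iodide at C10, primary alkylborane at C1 from a C1=C2 vinyl group), and C10–I goes back to a C9≡C10 alkyne. The butenolide is cut at C5–C6 and O–C15, the saturated lactone at C7–C8 and O–C12.
- Forward: the γ-lactone ring (C12, C11, C7, C8, O) comes first by Evans aldol/lactonization, then the butenolide ring (C15, C4, C5, C6, O) by Nozaki–Hiyama–Kishi coupling/lactonization, then the ten-membered ring by hydroboration/B-alkyl Suzuki–Miyaura closure, and the methylene last.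
- Enabling feature: in the ten-membered ring, C10 is an sp2 carbon of the ring-cis C9=C10 olefin and is joined to the only unfunctionalized two-carbon bridge, C1H2–C2H2, which ends at the oxygenated C3. C10 can therefore carry iodine and C1 boron, while the two five-membered lactones on C6–C7–C8 are closed beforehand and fold the chain.
- Stereochemistry: C7 and C8 come from the (S)-benzyloxazolidinone syn-aldol, C6 from Felkin/1,3-anti-controlled addition to the C6 aldehyde, and C3 from a Sharpless kinetic resolution. The C9=C10 geometry comes from hydroxyl-directed trans-hydrostannation, and C4=C5 from the Z-iodoacrylate.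

Key step: step 16

Remark: locants C1–C15 are the germacrane locants of the target (ring C1–C10; C11, C12, C13 on C7; C14 on C10; C15 on C4). In 12–26 the phosphonate-bearing C11 is drawn as the epimer trans to the C7 substituent; this centre is erased in step 17.

**Step 1**
Reactants: 1 but-2-yne-1,4-diol
Product: 2 4-[(tert-butyldiphenylsilyl)oxy]but-2-yn-1-ol
Conditions: NaH (1.0 equiv), THF, 0 °C → rt; then TBDPSCl (1.0 equiv)
Reagents that add atoms: tert-butyl(chloro)diphenylsilane, CC(C)(C)[Si](Cl)(c1ccccc1)c1ccccc1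
Why: O-silylation of the sparingly soluble monosodium alkoxide of the symmetric diol should favour mono-protection, and the two hydroxyls are equivalent so no regiochemistry arises.

**Step 2**
Reactants: 2 4-[(tert-butyldiphenylsilyl)oxy]but-2-yn-1-ol
Product: 3 4-[(tert-butyldiphenylsilyl)oxy]but-2-ynal
Conditions: Dess–Martin periodinane, CH2Cl2, 0 °C → rt
Reagents that add atoms: none
Why: Dess–Martin oxidation should convert the propargylic alcohol into the ynal under neutral conditions that leave the silyl ether untouched.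

**Step 3**
Reactants: 4 (4S)-4-benzyl-1,3-oxazolidin-2-one; 5 methyl 4-chloro-4-oxobutanoate
Product: 6 methyl 4-[(4S)-4-benzyl-2-oxo-1,3-oxazolidin-3-yl]-4-oxobutanoate
Conditions: n-BuLi, THF, −78 °C; then 5, −78 → 0 °C
Reagents that add atoms: none
Why: N-acylation of the lithiated oxazolidinone should occur at the acid chloride, which is far more electrophilic than the methyl ester at the other chain end.

**Step 4**
Reactants: 6 methyl 4-[(4S)-4-benzyl-2-oxo-1,3-oxazolidin-3-yl]-4-oxobutanoate; 3 4-[(tert-butyldiphenylsilyl)oxy]but-2-ynal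
Product: 8 (4S)-4-benzyl-3-{[(2S,3S)-2-{3-[(tert-butyldiphenylsilyl)oxy]prop-1-yn-1-yl}-5-oxooxolan-3-yl]carbonyl}-1,3-oxazolidin-2-one (trans-lactone), via syn-aldol hydroxy ester 7 (not isolated)
Conditions: Bu2BOTf, iPr2NEt, CH2Cl2, −78 → 0 °C; 3, −78 → 0 °C; pH 7 buffer, MeOH, H2O2, 0 °C; then p-TsOH (cat.), CH2Cl2, rt
Reagents that add atoms: none
Why: Evans syn-aldol reaction: the dibutylboron Z-enolate of the imide (the ester end is not enolized) should add to the ynal through a chair Zimmerman–Traxler transition state on the face opposite the benzyl group, which fixes C7 and C8, and acid then closes the new hydroxyl onto the methyl ester so that the syn aldol becomes the trans-disubstituted γ-lactone.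

**Step 5**
Reactants: 8 trans-lactone imide
Product: 9 (4R,5S)-5-{3-[(tert-butyldiphenylsilyl)oxy]prop-1-yn-1-yl}-4-(hydroxymethyl)oxolan-2-one
Conditions: NaBH4, THF/H2O (3:1), 0 °C → rt
Reagents that add atoms: none
Why: Reductive cleavage of the N-acyloxazolidinone should be selective because the imide carbonyl is much more electrophilic than the γ-lactone, the auxiliary is released intact, and migration of the lactone onto the new primary hydroxyl is disfavoured because it would pass through a bridged bicyclic orthoester.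

**Step 6**
Reactants: 9 hydroxymethyl lactone
Product: 10 (4R,5S)-5-{3-[(tert-butyldiphenylsilyl)oxy]prop-1-yn-1-yl}-4-{[(triethylsilyl)oxy]methyl}oxolan-2-one
Conditions: TESCl, imidazole, CH2Cl2, 0 °C
Reagents that add atoms: chlorotriethylsilane, CC[Si](Cl)(CC)CC
Why: Standard silylation of the primary alcohol shields it from the strong base of the next step.

**Step 7**
Reactants: 10 triethylsilyl ether lactone
Product: 12 diethyl [(3S,4R,5S)-5-{3-[(tert-butyldiphenylsilyl)oxy]prop-1-yn-1-yl}-2-oxo-4-{[(triethylsilyl)oxy]methyl}oxolan-3-yl]phosphonate, via ketene acetal phosphate 11 (not isolated)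
Conditions: LiN(iPr)2 (2.1 equiv), THF, −78 °C; ClP(O)(OEt)2 (1.05 equiv), −78 °C → rt; AcOH
Reagents that add atoms: diethyl chlorophosphate, CCOP(=O)(Cl)OCC
Why: Vinyl phosphate–phosphonate rearrangement: the lactone enolate is O-phosphorylated, the second equivalent of amide base lithiates C11 and triggers the 1,3-shift of phosphorus from oxygen to carbon, and protonation should give the phosphonate trans to the C7 substituent at an epimerizable, later erased centre.

**Step 8**
Reactants: 12 phosphono lactone triethylsilyl ether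
Product: 13 diethyl [(3S,4R,5S)-5-{3-[(tert-butyldiphenylsilyl)oxy]prop-1-yn-1-yl}-4-(hydroxymethyl)-2-oxooxolan-3-yl]phosphonate
Conditions: AcOH/THF/H2O (3:1:1), rt
Reagents that add atoms: none
Why: Acid-catalysed solvolysis should remove the primary triethylsilyl ether far faster than the hindered tert-butyldiphenylsilyl ether.

**Step 9**
Reactants: 13 phosphono lactone alcohol
Product: 14 diethyl [(3S,4S,5S)-5-{3-[(tert-butyldiphenylsilyl)oxy]prop-1-yn-1-yl}-4-formyl-2-oxooxolan-3-yl]phosphonate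
Conditions: Dess–Martin periodinane, CH2Cl2, 0 °C → rt; used at once
Reagents that add atoms: none
Why: Dess–Martin oxidation under neutral conditions should give the β-acyloxy aldehyde without base-induced β-elimination, and any epimerization at C7 would only return the favoured trans arrangement.

**Step 10**
Reactants: 15 methyl prop-2-ynoate; 16 prop-2-enal
Product: 17 methyl (2Z)-3-hydroxy-2-(iodomethylidene)pent-4-enoate (racemic at C3)
Conditions: MgI2 (1.2 equiv), CH2Cl2, 0 °C; aqueous work-up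
Reagents that add atoms: magnesium diiodide, [Mg+2].[I-].[I-]
Why: Halo-aldol (β-iodo Morita–Baylis–Hillman) reaction: iodide adds to the propiolate to give a magnesium β-iodo allenolate that should add 1,2 to acrolein and deliver the Z isomer (iodine cis to the ester), the carbinol being formed racemic.

**Step 11**
Reactants: 17 racemic iodo-dienol ester
Product: 18 methyl (2Z,3S)-3-hydroxy-2-(iodomethylidene)pent-4-enoate
Conditions: Ti(OiPr)4 (0.2 equiv), L-(+)-diisopropyl tartrate (0.24 equiv), t-BuOOH (0.6 equiv), 4 Å molecular sieves, CH2Cl2, −20 °C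
Reagents that add atoms: none
Why: Sharpless kinetic resolution: with L-(+)-tartrate the titanium tartrate peroxide should epoxidize the vinyl group of the 3R carbinol rapidly (the electron-poor iodoacrylate olefin is inert), so the 3S alcohol, the slow-reacting enantiomer by the Sharpless mnemonic, is recovered.

**Step 12**
Reactants: 18 (3S)-iodo-dienol ester
Product: 19 methyl (2Z,3S)-2-(iodomethylidene)-3-[(2-methylpropanoyl)oxy]pent-4-enoate
Conditions: isobutyryl chloride, pyridine, CH2Cl2, 0 °C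
Reagents that add atoms: 2-methylpropanoyl chloride, CC(C)C(Cl)=O
Why: Acylation of the secondary alcohol with the acid chloride and pyridine avoids a nucleophilic catalyst such as DMAP, which could displace iodide from the β-iodoacrylate.

**Step 13**
Reactants: 14 phosphono lactone aldehyde; 19 Z-iodoacrylate isobutyrate
Product: 21 diethyl [(3S,4R,5S)-5-{3-[(tert-butyldiphenylsilyl)oxy]prop-1-yn-1-yl}-4-{(2R)-4-[(1S)-1-(2-methylpropanoyloxy)prop-2-en-1-yl]-5-oxo-2,5-dihydrofuran-2-yl}-2-oxooxolan-3-yl]phosphonate, via Z-hydroxy enoate 20 (not isolated)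
Conditions: CrCl2 (4 equiv), NiCl2 (2 mol %), DMSO, rt; 19 (1.5 equiv)
Reagents that add atoms: none
Why: Nozaki–Hiyama–Kishi coupling: zerovalent nickel inserts into the activated alkenyl C–I bond, transmetalation gives an alkenylchromium species that adds only to the aldehyde, and the chromium alkoxide lactonizes onto the cis ester to give the butenolide; the 6R configuration is expected from Felkin–Anh attack anti to the C7–C11 bond (the branch carrying the bulky phosphonate) reinforced by 1,3-anti induction from the β-acyloxy group at C8.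

**Step 14**
Reactants: 21 silyl-protected bis-lactone
Product: 22 diethyl [(3S,4R,5S)-5-(3-hydroxyprop-1-yn-1-yl)-4-{(2R)-4-[(1S)-1-(2-methylpropanoyloxy)prop-2-en-1-yl]-5-oxo-2,5-dihydrofuran-2-yl}-2-oxooxolan-3-yl]phosphonate
Conditions: HF·pyridine, pyridine, THF, 0 °C → rt
Reagents that add atoms: none
Why: Buffered fluoride desilylation should free the C14 hydroxyl without touching the isobutyrate, the lactones or the phosphonate.

**Step 15**
Reactants: 22 propargylic alcohol bis-lactone
Product: 24 diethyl [(3S,4R,5S)-5-[(1Z)-3-hydroxy-2-iodoprop-1-en-1-yl]-4-{(2R)-4-[(1S)-1-(2-methylpropanoyloxy)prop-2-en-1-yl]-5-oxo-2,5-dihydrofuran-2-yl}-2-oxooxolan-3-yl]phosphonate, via Z-alkenylstannane 23 (not isolated)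
Conditions: Bu3SnH (1.1 equiv), [Cp*RuCl]4 (2.5 mol %), CH2Cl2, rt; then I2, 0 °C
Reagents that add atoms: iodine, II
Why: Hydroxyl-directed ruthenium-catalysed trans-hydrostannation should place tin on the alkyne carbon proximal to the free C14 hydroxyl (C10) and hydrogen anti on C9, so that tin is cis to C8, and iododestannylation with retention then gives the Z-iodoalkene while the other olefins stay untouched.

**Step 16**
Reactants: 24 Z-iodoalkene with terminal vinyl group
Product: 26 diethyl [(3S,4Z,6R,7R,8R,9E,11S)-14-hydroxy-3-(2-methylpropanoyloxy)-12,8:15,6-diolido-13-norgermacra-4,9-dien-11-yl]phosphonate (ten-membered carbocycle), via B-alkyl-9-BBN borane 25 (not isolated)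
Conditions: 9-BBN (3 equiv), THF, 0 °C → rt; then slow addition to PdCl2(dppf) (20 mol %), AsPh3, Cs2CO3, DMF/THF/H2O, 45 °C, final 1 mM
Reagents that add atoms: none
Why: 9-BBN adds anti-Markovnikov to the only monosubstituted olefin (C1=C2) to give the primary alkylborane 25, whose borate transmetalates to the alkenylpalladium iodide formed by oxidative addition of zerovalent palladium into C10–I, and reductive elimination forges C1–C10. The closest known reaction type is the intramolecular B-alkyl Suzuki–Miyaura macrocyclization used for medium and large carbocycles. The ten-membered ring closes in an endo sense with respect to the C9=C10 olefin (both olefin carbons end up in the ring) through an eleven-membered palladacycle. No stereocentre is created; the olefin geometry set in step 15 is retained through oxidative addition and reductive elimination, so C8 and C1 end up cis as the ring requires. The step needs intramolecular over intermolecular coupling, which high dilution and slow addition secure, helped by the trans-fused lactone and the rigid butenolide that hold the two side chains on C6–C7–C8 in a turn, with the C10–I bond on the cis side pointing toward C1. Chemoselectivity in the hydroboration rests on the butenolide and iodoalkene being trisubstituted and on C11 being sp3 (phosphonate in place of the exocyclic olefin), and dppf as a wide-bite-angle ligand should make reductive elimination outrun β-hydride elimination.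

**Step 17**
Reactants: 26 macrocyclic phosphonate
Product: 27 (3S,4Z,6R,7S,8R,9E)-14-hydroxy-3-(2-methylpropanoyloxy)germacra-4,9,11(13)-triene-12,8:15,6-diolide (CNP0322767.4)
Conditions: aq. HCHO (37 %), K2CO3, THF, 0 °C → rt
Reagents that add atoms: formaldehyde, C=O
Why: Horner–Wadsworth–Emmons olefination of the lactone-stabilized phosphonate carbanion with formaldehyde under mild carbonate base should install the exocyclic C11=C13 methylene and erase the C11 stereocentre.

**Compound list**
1 | but-2-yne-1,4-diol | OCC#CCO | starting material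
2 | 4-[(tert-butyldiphenylsilyl)oxy]but-2-yn-1-ol | OCC#CCO[Si](c1ccccc1)(c1ccccc1)C(C)(C)C | intermediate
3 | 4-[(tert-butyldiphenylsilyl)oxy]but-2-ynal | O=CC#CCO[Si](c1ccccc1)(c1ccccc1)C(C)(C)C | intermediate
4 | (4S)-4-benzyl-1,3-oxazolidin-2-one | O=C1N[C@@H](Cc2ccccc2)CO1 | starting material
5 | methyl 4-chloro-4-oxobutanoate | COC(=O)CCC(Cl)=O | starting material
6 | methyl 4-[(4S)-4-benzyl-2-oxo-1,3-oxazolidin-3-yl]-4-oxobutanoate | COC(=O)CCC(=O)N1[C@@H](Cc2ccccc2)COC1=O | intermediate
7 | methyl (3S,4S)-3-{[(4S)-4-benzyl-2-oxo-1,3-oxazolidin-3-yl]carbonyl}-7-[(tert-butyldiphenylsilyl)oxy]-4-hydroxyhept-5-ynoate | COC(=O)C[C@H](C(=O)N1[C@@H](Cc2ccccc2)COC1=O)[C@H](O)C#CCO[Si](c1ccccc1)(c1ccccc1)C(C)(C)C | intermediate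
8 | (4S)-4-benzyl-3-{[(2S,3S)-2-{3-[(tert-butyldiphenylsilyl)oxy]prop-1-yn-1-yl}-5-oxooxolan-3-yl]carbonyl}-1,3-oxazolidin-2-one | O=C1C[C@H](C(=O)N2[C@@H](Cc3ccccc3)COC2=O)[C@@H](C#CCO[Si](c3ccccc3)(c3ccccc3)C(C)(C)C)O1 | intermediate
9 | (4R,5S)-5-{3-[(tert-butyldiphenylsilyl)oxy]prop-1-yn-1-yl}-4-(hydroxymethyl)oxolan-2-one | O=C1C[C@H](CO)[C@@H](C#CCO[Si](c2ccccc2)(c2ccccc2)C(C)(C)C)O1 | intermediate
10 | (4R,5S)-5-{3-[(tert-butyldiphenylsilyl)oxy]prop-1-yn-1-yl}-4-{[(triethylsilyl)oxy]methyl}oxolan-2-one | O=C1C[C@H](CO[Si](CC)(CC)CC)[C@@H](C#CCO[Si](c2ccccc2)(c2ccccc2)C(C)(C)C)O1 | intermediate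
11 | diethyl (2S,3R)-2-{3-[(tert-butyldiphenylsilyl)oxy]prop-1-yn-1-yl}-3-{[(triethylsilyl)oxy]methyl}-2,3-dihydrofuran-5-yl phosphate | CCOP(=O)(OCC)OC1=C[C@H](CO[Si](CC)(CC)CC)[C@@H](C#CCO[Si](c2ccccc2)(c2ccccc2)C(C)(C)C)O1 | intermediate
12 | diethyl [(3S,4R,5S)-5-{3-[(tert-butyldiphenylsilyl)oxy]prop-1-yn-1-yl}-2-oxo-4-{[(triethylsilyl)oxy]methyl}oxolan-3-yl]phosphonate | O=C1[C@@H](P(=O)(OCC)OCC)[C@H](CO[Si](CC)(CC)CC)[C@@H](C#CCO[Si](c2ccccc2)(c2ccccc2)C(C)(C)C)O1 | intermediate
13 | diethyl [(3S,4R,5S)-5-{3-[(tert-butyldiphenylsilyl)oxy]prop-1-yn-1-yl}-4-(hydroxymethyl)-2-oxooxolan-3-yl]phosphonate | O=C1[C@@H](P(=O)(OCC)OCC)[C@H](CO)[C@@H](C#CCO[Si](c2ccccc2)(c2ccccc2)C(C)(C)C)O1 | intermediate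
14 | diethyl [(3S,4S,5S)-5-{3-[(tert-butyldiphenylsilyl)oxy]prop-1-yn-1-yl}-4-formyl-2-oxooxolan-3-yl]phosphonate | O=C1[C@@H](P(=O)(OCC)OCC)[C@H](C=O)[C@@H](C#CCO[Si](c2ccccc2)(c2ccccc2)C(C)(C)C)O1 | intermediate
15 | methyl prop-2-ynoate | C#CC(=O)OC | starting material
16 | prop-2-enal (acrolein) | C=CC=O | starting material
17 | methyl (2Z)-3-hydroxy-2-(iodomethylidene)pent-4-enoate, racemic | C=CC(O)/C(C(=O)OC)=C/I | intermediate
18 | methyl (2Z,3S)-3-hydroxy-2-(iodomethylidene)pent-4-enoate | C=C[C@H](O)/C(C(=O)OC)=C/I | intermediate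
19 | methyl (2Z,3S)-2-(iodomethylidene)-3-[(2-methylpropanoyl)oxy]pent-4-enoate | C=C[C@H](OC(=O)C(C)C)/C(C(=O)OC)=C/I | intermediate
20 | methyl (2Z,4R)-4-[(2S,3R,4S)-2-{3-[(tert-butyldiphenylsilyl)oxy]prop-1-yn-1-yl}-4-(diethoxyphosphoryl)-5-oxooxolan-3-yl]-4-hydroxy-2-[(1S)-1-(2-methylpropanoyloxy)prop-2-en-1-yl]but-2-enoate | C=C[C@H](OC(=O)C(C)C)/C(C(=O)OC)=C/[C@@H](O)[C@@H]1[C@@H](C#CCO[Si](c2ccccc2)(c2ccccc2)C(C)(C)C)OC(=O)[C@H]1P(=O)(OCC)OCC | intermediate
21 | diethyl [(3S,4R,5S)-5-{3-[(tert-butyldiphenylsilyl)oxy]prop-1-yn-1-yl}-4-{(2R)-4-[(1S)-1-(2-methylpropanoyloxy)prop-2-en-1-yl]-5-oxo-2,5-dihydrofuran-2-yl}-2-oxooxolan-3-yl]phosphonate | C=C[C@H](OC(=O)C(C)C)C1=C[C@@H](OC1=O)[C@@H]2[C@@H](C#CCO[Si](c3ccccc3)(c3ccccc3)C(C)(C)C)OC(=O)[C@H]2P(=O)(OCC)OCC | intermediate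
22 | diethyl [(3S,4R,5S)-5-(3-hydroxyprop-1-yn-1-yl)-4-{(2R)-4-[(1S)-1-(2-methylpropanoyloxy)prop-2-en-1-yl]-5-oxo-2,5-dihydrofuran-2-yl}-2-oxooxolan-3-yl]phosphonate | C=C[C@H](OC(=O)C(C)C)C1=C[C@@H](OC1=O)[C@@H]2[C@@H](C#CCO)OC(=O)[C@H]2P(=O)(OCC)OCC | intermediate
23 | diethyl [(3S,4R,5S)-5-[(1Z)-3-hydroxy-2-(tributylstannyl)prop-1-en-1-yl]-4-{(2R)-4-[(1S)-1-(2-methylpropanoyloxy)prop-2-en-1-yl]-5-oxo-2,5-dihydrofuran-2-yl}-2-oxooxolan-3-yl]phosphonate | C=C[C@H](OC(=O)C(C)C)C1=C[C@@H](OC1=O)[C@@H]2[C@@H](/C=C(/CO)[Sn](CCCC)(CCCC)CCCC)OC(=O)[C@H]2P(=O)(OCC)OCC | intermediate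
24 | diethyl [(3S,4R,5S)-5-[(1Z)-3-hydroxy-2-iodoprop-1-en-1-yl]-4-{(2R)-4-[(1S)-1-(2-methylpropanoyloxy)prop-2-en-1-yl]-5-oxo-2,5-dihydrofuran-2-yl}-2-oxooxolan-3-yl]phosphonate | C=C[C@H](OC(=O)C(C)C)C1=C[C@@H](OC1=O)[C@@H]2[C@@H](/C=C(/CO)I)OC(=O)[C@H]2P(=O)(OCC)OCC | intermediate
25 | diethyl [(3S,4R,5S)-5-[(1Z)-3-(9-borabicyclo[3.3.1]nonan-9-yloxy)-2-iodoprop-1-en-1-yl]-4-{(2R)-4-[(1S)-3-(9-borabicyclo[3.3.1]nonan-9-yl)-1-(2-methylpropanoyloxy)propyl]-5-oxo-2,5-dihydrofuran-2-yl}-2-oxooxolan-3-yl]phosphonate | C(C[C@H](OC(=O)C(C)C)C1=C[C@@H](OC1=O)[C@@H]2[C@@H](/C=C(/COB3C4CCCC3CCC4)I)OC(=O)[C@H]2P(=O)(OCC)OCC)B5C6CCCC5CCC6 | intermediate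
26 | diethyl [(3S,4Z,6R,7R,8R,9E,11S)-14-hydroxy-3-(2-methylpropanoyloxy)-12,8:15,6-diolido-13-norgermacra-4,9-dien-11-yl]phosphonate | CCOP(=O)(OCC)[C@@H]1C(=O)O[C@@H]2/C=C(/CO)CC[C@H](OC(=O)C(C)C)C3=C[C@@H](OC3=O)[C@@H]12 | intermediate
27 | (3S,4Z,6R,7S,8R,9E)-14-hydroxy-3-(2-methylpropanoyloxy)germacra-4,9,11(13)-triene-12,8:15,6-diolide (CNP0322767.4) | C=C1C(=O)O[C@@H]2/C=C(/CO)CC[C@H](OC(=O)C(C)C)C3=C[C@@H](OC3=O)[C@@H]12 | target

**Totals**
Total step count: 17. Longest linear sequence: 13 steps (steps 1, 2, 4–9, 13–17, from but-2-yne-1,4-diol).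

**Steps most likely to fail**

Step 16. The intramolecular transmetalation that closes the strained ten-membered ring (which must accommodate the ring-trans C4=C5 of the bridging butenolide) may be slower than intermolecular coupling, protodeboronation or β-hydride elimination, so that oligomers or reduced open-chain material dominate. The fallback sets out from 24 and avoids a preformed organometallic. Hydrozirconation of the terminal vinyl group (Cp2Zr(H)Cl, THF, rt) followed by iodine would give the primary iodide diethyl [(3S,4R,5S)-5-[(1Z)-3-hydroxy-2-iodoprop-1-en-1-yl]-4-{(2R)-4-[(1S)-3-iodo-1-(2-methylpropanoyloxy)propyl]-5-oxo-2,5-dihydrofuran-2-yl}-2-oxooxolan-3-yl]phosphonate F1. A nickel-catalysed reductive cross-electrophile coupling of its alkyl and alkenyl iodide termini (NiCl2(dme), 4,4′-di-tert-butyl-2,2′-bipyridine, Mn powder, DMA, slow addition at high dilution) would then close the same C1–C10 bond and return to the route at 26.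

Step 13. Facial selectivity in the addition to the α-branched aldehyde may be poor, and the β-acyloxy aldehyde may suffer β-elimination under the Lewis-acidic chromium salts. The fallback sets out from 14 and fixes C6 by reagent-controlled reduction of a ketone instead.
- Pinnick oxidation (NaClO2, NaH2PO4, 2-methylbut-2-ene) would give (2S,3S,4S)-2-{3-[(tert-butyldiphenylsilyl)oxy]prop-1-yn-1-yl}-4-(diethoxyphosphoryl)-5-oxooxolane-3-carboxylic acid F2.
- 1-Chloro-N,N,2-trimethylprop-1-en-1-amine would convert it, without isolation, into (2S,3R,4S)-2-{3-[(tert-butyldiphenylsilyl)oxy]prop-1-yn-1-yl}-4-(diethoxyphosphoryl)-5-oxooxolane-3-carbonyl chloride F3.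
- In parallel, 19 would be stannylated (hexamethyldistannane, Pd(PPh3)4) to methyl (2Z,3S)-3-[(2-methylpropanoyl)oxy]-2-[(trimethylstannyl)methylidene]pent-4-enoate F4.
- Stille acylation of F4 by F3 (Pd2(dba)3, tri(2-furyl)phosphine) would give the Z-keto enoate methyl (2Z)-4-[(2S,3S,4S)-2-{3-[(tert-butyldiphenylsilyl)oxy]prop-1-yn-1-yl}-4-(diethoxyphosphoryl)-5-oxooxolan-3-yl]-2-[(1S)-1-(2-methylpropanoyloxy)prop-2-en-1-yl]-4-oxobut-2-enoate F5.
- Corey–Bakshi–Shibata reduction with catecholborane at −78 °C should give hydroxy ester 20, which lactonizes to 21, where the route is rejoined. The (R)-configured catalyst is the one to use if the alkenyl branch acts as the large group.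

Step 10. Acrolein may undergo conjugate addition or oligomerize under magnesium iodide, and the Z geometry may erode before work-up. The fallback sets out from 15 and 16 and uses a low-temperature catalytic asymmetric three-component coupling. Iodotrimethylsilane and a chiral prolinol-derived oxazaborolidinium triflimide (20 mol %, CH2Cl2, −78 °C) would generate a silyl β-iodo allenolate that adds to the catalyst-bound aldehyde to give methyl (2Z,3S)-2-(iodomethylidene)-3-[(trimethylsilyl)oxy]pent-4-enoate F6. The catalyst enantiomer is the one that exposes the aldehyde face leading to 3S. Dilute HCl would release 18 directly, so that 17 and the resolution of step 11 are bypassed and the route is rejoined at 18.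

Further compounds
F1 | step 16 | diethyl [(3S,4R,5S)-5-[(1Z)-3-hydroxy-2-iodoprop-1-en-1-yl]-4-{(2R)-4-[(1S)-3-iodo-1-(2-methylpropanoyloxy)propyl]-5-oxo-2,5-dihydrofuran-2-yl}-2-oxooxolan-3-yl]phosphonate | ICC[C@H](OC(=O)C(C)C)C1=C[C@@H](OC1=O)[C@@H]2[C@@H](/C=C(/CO)I)OC(=O)[C@H]2P(=O)(OCC)OCC
F2 | step 13 | (2S,3S,4S)-2-{3-[(tert-butyldiphenylsilyl)oxy]prop-1-yn-1-yl}-4-(diethoxyphosphoryl)-5-oxooxolane-3-carboxylic acid | OC(=O)[C@@H]1[C@@H](C#CCO[Si](c2ccccc2)(c2ccccc2)C(C)(C)C)OC(=O)[C@H]1P(=O)(OCC)OCC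
F3 | step 13 | (2S,3R,4S)-2-{3-[(tert-butyldiphenylsilyl)oxy]prop-1-yn-1-yl}-4-(diethoxyphosphoryl)-5-oxooxolane-3-carbonyl chloride | ClC(=O)[C@@H]1[C@@H](C#CCO[Si](c2ccccc2)(c2ccccc2)C(C)(C)C)OC(=O)[C@H]1P(=O)(OCC)OCC
F4 | step 13 | methyl (2Z,3S)-3-[(2-methylpropanoyl)oxy]-2-[(trimethylstannyl)methylidene]pent-4-enoate | C=C[C@H](OC(=O)C(C)C)/C(C(=O)OC)=C/[Sn](C)(C)C
F5 | step 13 | methyl (2Z)-4-[(2S,3S,4S)-2-{3-[(tert-butyldiphenylsilyl)oxy]prop-1-yn-1-yl}-4-(diethoxyphosphoryl)-5-oxooxolan-3-yl]-2-[(1S)-1-(2-methylpropanoyloxy)prop-2-en-1-yl]-4-oxobut-2-enoate | C=C[C@H](OC(=O)C(C)C)/C(C(=O)OC)=C/C(=O)[C@@H]1[C@@H](C#CCO[Si](c2ccccc2)(c2ccccc2)C(C)(C)C)OC(=O)[C@H]1P(=O)(OCC)OCC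
F6 | step 10 | methyl (2Z,3S)-2-(iodomethylidene)-3-[(trimethylsilyl)oxy]pent-4-enoate | C=C[C@H](O[Si](C)(C)C)/C(C(=O)OC)=C/I
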